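**Plan**

- Target: 5,5'-dihydroxy-6,7,2',3'-tetramethoxyflavone (achiral). Ring B carries oxygen at C2' and C5' in a para relationship, with the chromone on C1' beside C2' – the 4-alkoxyphenol pattern that a carbene/alkyne/CO benzannulation delivers.
- Retrosynthesis: C5–OH and C5'–OH are unmasked last (from OMe and O-iPr) and C2'–OMe comes from a phenol. Ring B is then cut at C5'–C6', C1'–C2' and C2'–C3' into 2-ethynyl-5,6,7-trimethoxychromone, one CO ligand and a (2-methoxyvinyl)(isopropoxy)carbene complex of zerovalent chromium.
- Alkyne arm: ring A is bought as 3,4,5-trimethoxyphenol; C-acetylation, oxalate condensation and cyclodehydration close ring C; the C2 ester is taken through alcohol and aldehyde to the ethyne.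
- Carbene arm: bromoacetaldehyde dimethyl acetal gives (Z)-1-bromo-2-methoxyethene, whose lithio derivative adds to Cr(CO)6; O-isopropylation follows.
- Ring order forward: A (bought), C, then B last in the benzannulation; O-methylation at C2' and one BCl3 treatment finish the target.
- Stereochemistry: the target has none; the only stereo-element on the way, the enol ether geometry of the carbene arm, is erased when ring B aromatises.

Key step: step 9

Remark: the Z and the E isomer of the 2-methoxyvinyl carbene converge on the same arene, so the Z isomer, the one delivered by the non-eliminating Z-vinyllithium, is carried; isomerisation on handling is of no consequence.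

**Route**

Step 1
Reactants: 1 3,4,5-trimethoxyphenol
Product: 3 1-(6-hydroxy-2,3,4-trimethoxyphenyl)ethan-1-one, via difluoroboron chelate 2 (not isolated)
Conditions: AcOH, BF3·OEt2, 90 °C; then aq. NaOAc, rt
Reagents that add atoms: acetic acid, CC(=O)O
Why: BF3-promoted Friedel–Crafts C-acetylation of the electron-rich phenol occurs ortho to the hydroxyl (the two ortho positions are equivalent, the para position is blocked), and the product is held as its difluoroboron chelate, which prevents a second acylation and is hydrolysed on work-up.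

Step 2
Reactants: 3 1-(6-hydroxy-2,3,4-trimethoxyphenyl)ethan-1-one; 4 diethyl oxalate
Product: 6 ethyl 5,6,7-trimethoxy-4-oxo-4H-chromene-2-carboxylate, via diketo ester 5 (not isolated)
Conditions: NaOEt, EtOH, 0 °C to reflux; then conc. HCl, EtOH, reflux
Reagents that add atoms: none
Why: Crossed Claisen condensation of the methyl ketone with the non-enolisable oxalate, followed by acid-catalysed cyclodehydration of the phenol onto the new α-keto ester carbonyl, is the classical chromone-2-carboxylate synthesis and closes ring C without touching the methyl ethers.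

Step 3
Reactants: 6 ethyl 5,6,7-trimethoxy-4-oxo-4H-chromene-2-carboxylate
Product: 7 2-(hydroxymethyl)-5,6,7-trimethoxy-4H-chromen-4-one
Conditions: NaBH4, MeOH/THF, 0 °C
Reagents that add atoms: none
Why: Chemoselective borohydride reduction: the ester, activated by the electron-poor pyranone carbon C2, is reduced at 0 °C, whereas the C4 carbonyl is a deactivated vinylogous ester flanked by the C5 methoxy group.

Step 4
Reactants: 7 2-(hydroxymethyl)-5,6,7-trimethoxy-4H-chromen-4-one
Product: 8 5,6,7-trimethoxy-4-oxo-4H-chromene-2-carbaldehyde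
Conditions: Dess–Martin periodinane, CH2Cl2, rt
Reagents that add atoms: none
Why: Dess–Martin oxidation takes the primary, allylic-type alcohol to the aldehyde under neutral anhydrous conditions and cannot over-oxidise; the hydrate-prone aldehyde is used at once.

Step 5
Reactants: 8 5,6,7-trimethoxy-4-oxo-4H-chromene-2-carbaldehyde
Product: 9 2-ethynyl-5,6,7-trimethoxy-4H-chromen-4-one
Conditions: dimethyl (1-diazo-2-oxopropyl)phosphonate, K2CO3, MeOH/THF, 0 °C to rt
Reagents that add atoms: dimethyl (1-diazo-2-oxopropyl)phosphonate, CC(=O)C(=[N+]=[N-])P(=O)(OC)OC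
Why: Ohira–Bestmann (Seyferth–Gilbert) homologation: methanolysis of the reagent releases the diazomethylphosphonate anion, which olefinates the aldehyde, and loss of N2 with 1,2-hydrogen shift of the alkylidene carbene gives the terminal alkyne under carbonate basicity that the chromone should tolerate at low temperature.

Step 6
Reactants: 10 bromoacetaldehyde dimethyl acetal
Product: 12 (Z)-1-bromo-2-methoxyethene, via 1,2-dibromo-1-methoxyethane 11 (not isolated)
Conditions: AcBr, ZnBr2 (cat.), 0 to 40 °C; volatiles removed; then PhNEt2, 95 °C, product distilled out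
Reagents that add atoms: none
Why: Acetyl bromide exchanges one methoxy group of the acetal for bromide (acetal-to-α-halo-ether cleavage through the oxocarbenium ion) and the tertiary aniline then removes HBr in an E2 dehydrohalogenation, which by analogy with the ethyl homologue should give mainly the cis-configured Z enol ether, purified by distillation.

Step 7
Reactants: 12 (Z)-1-bromo-2-methoxyethene; 13 hexacarbonylchromium Cr(CO)6
Product: 16 tetramethylammonium pentacarbonyl[(Z)-3-methoxyacryloyl]chromate, via (Z)-2-methoxyvinyllithium 14 (not isolated), via lithium acylchromate 15 (not isolated)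
Conditions: t-BuLi (2 equiv), Et2O, −78 °C; Cr(CO)6, THF, −78 to −20 °C; then Me4NBr, degassed H2O, 0 °C
Reagents that add atoms: tetramethylammonium bromide, C[N+](C)(C)C.[Br-]
Why: Bromine–lithium exchange proceeds with retention to the Z-vinyllithium, whose O→Li contact and syn arrangement suppress β-elimination of LiOMe at low temperature, and its addition to a CO ligand of Cr(CO)6 is the first stage of the Fischer carbene synthesis, the acylate being secured as its easily handled tetramethylammonium salt by cation metathesis.

Step 8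
Reactants: 16 tetramethylammonium pentacarbonyl[(Z)-3-methoxyacryloyl]chromate
Product: 18 pentacarbonyl[(Z)-3-methoxy-1-(propan-2-yloxy)prop-2-en-1-ylidene]chromium, via acetoxycarbene complex 17 (not isolated)
Conditions: AcBr, CH2Cl2, −40 °C; then i-PrOH, −40 to 0 °C
Reagents that add atoms: propan-2-ol, CC(C)O
Why: O-Acylation of the acylchromate gives an acyloxycarbene that is strongly electrophilic at the carbene carbon, and addition–elimination by propan-2-ol delivers the isopropoxy carbene, the standard entry to secondary-alkoxy Fischer carbene complexes that direct O-alkylation does not reach.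

Step 9
Reactants: 9 2-ethynyl-5,6,7-trimethoxy-4H-chromen-4-one; 18 pentacarbonyl[(Z)-3-methoxy-1-(propan-2-yloxy)prop-2-en-1-ylidene]chromium (1.3 equiv)
Product: 20 2-[2-hydroxy-3-methoxy-5-(propan-2-yloxy)phenyl]-5,6,7-trimethoxy-4H-chromen-4-one, via tricarbonylchromium arene complex 19 (not isolated)
Conditions: toluene (degassed), 70 °C, Ar; then air, CH2Cl2, daylight, rt
Reagents that add atoms: none
Why: Thermal loss of one CO from 18 opens a site on chromium for the alkyne, which inserts into the chromium–carbene bond with its unsubstituted terminus bonded to the carbene carbon (C5'–C6'), so that chromium sits on the chromonyl-bearing carbon C1', where CO insertion gives a chromium-bound dienylketene (C1'–C2'). The six-membered ring B then closes by 6π-electrocyclisation of this dienylketene, the ketene carbon C2' bonding to the methoxy-bearing vinyl terminus C3', and tautomerisation of the cyclohexadienone gives the phenol, first as its Cr(CO)3 complex 19 and, after exposure to air and light, in free form. The closest known reaction type is the Dötz benzannulation of alkenyl(alkoxy)carbene pentacarbonylchromium complexes with terminal aryl- and alkenyl-substituted alkynes, which gives 4-alkoxyphenols, and 3-furyl carbene complexes show that an oxygen-bearing β-carbon can close onto the ketene. No stereocentre is formed, and the Z or E geometry of the vinyl group disappears in the arene. The regioselectivity needed (chromone ortho to the new hydroxyl, hydrogen at C6') is secured by the terminal alkyne, whose single substituent is kept away from the carbene substituents during insertion. The chemoselectivity needed (CO insertion to the phenol, not five-membered-ring formation) is favoured by the alkenyl carbene, its O-alkyl rather than amino donor, and the non-coordinating solvent.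

Step 10
Reactants: 20 2-[2-hydroxy-3-methoxy-5-(propan-2-yloxy)phenyl]-5,6,7-trimethoxy-4H-chromen-4-one
Product: 21 2-[2,3-dimethoxy-5-(propan-2-yloxy)phenyl]-5,6,7-trimethoxy-4H-chromen-4-one
Conditions: MeI, K2CO3, DMF, 40 °C
Reagents that add atoms: iodomethane, CI
Why: Williamson O-methylation of the only free phenol; C5 is still a methyl ether at this stage, so no selectivity between hydroxyl groups is required.

Step 11
Reactants: 21 2-[2,3-dimethoxy-5-(propan-2-yloxy)phenyl]-5,6,7-trimethoxy-4H-chromen-4-one
Product: 23 5-hydroxy-2-(5-hydroxy-2,3-dimethoxyphenyl)-6,7-dimethoxy-4H-chromen-4-one, via bis(dichloroboryl) ether 22 (not isolated)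
Conditions: BCl3 (about 4 equiv), CH2Cl2, −78 to 0 °C; then H2O, rt
Reagents that add atoms: none
Why: BCl3 ether cleavage removes the secondary isopropyl group far faster than a methyl group and demethylates the C5 methoxy through the six-membered boron chelate with the C4 carbonyl, while the four remaining methyl ethers have neither feature at 0 °C; the aryloxy(dichloro)boranes are hydrolysed on work-up.

**Compound list**

1 | 3,4,5-trimethoxyphenol | COc1cc(O)cc(OC)c1OC | starting material
2 | difluoroboron chelate of 1-(6-hydroxy-2,3,4-trimethoxyphenyl)ethan-1-one | CC1=[O+][B-](F)(F)Oc2cc(OC)c(OC)c(OC)c21 | intermediate (not isolated)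
3 | 1-(6-hydroxy-2,3,4-trimethoxyphenyl)ethan-1-one | CC(=O)c1c(O)cc(OC)c(OC)c1OC | intermediate
4 | diethyl oxalate | CCOC(=O)C(=O)OCC | starting material
5 | ethyl 4-(6-hydroxy-2,3,4-trimethoxyphenyl)-2,4-dioxobutanoate | CCOC(=O)C(=O)CC(=O)c1c(O)cc(OC)c(OC)c1OC | intermediate (not isolated)
6 | ethyl 5,6,7-trimethoxy-4-oxo-4H-chromene-2-carboxylate | CCOC(=O)c1cc(=O)c2c(OC)c(OC)c(OC)cc2o1 | intermediate
7 | 2-(hydroxymethyl)-5,6,7-trimethoxy-4H-chromen-4-one | OCc1cc(=O)c2c(OC)c(OC)c(OC)cc2o1 | intermediate
8 | 5,6,7-trimethoxy-4-oxo-4H-chromene-2-carbaldehyde | O=Cc1cc(=O)c2c(OC)c(OC)c(OC)cc2o1 | intermediate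
9 | 2-ethynyl-5,6,7-trimethoxy-4H-chromen-4-one | C#Cc1cc(=O)c2c(OC)c(OC)c(OC)cc2o1 | intermediate
10 | bromoacetaldehyde dimethyl acetal (2-bromo-1,1-dimethoxyethane) | COC(CBr)OC | starting material
11 | 1,2-dibromo-1-methoxyethane (racemic) | COC(Br)CBr | intermediate (not isolated)
12 | (Z)-1-bromo-2-methoxyethene | CO/C=C\Br | intermediate
13 | hexacarbonylchromium Cr(CO)6 | O=C=[Cr](=C=O)(=C=O)(=C=O)(=C=O)=C=O | starting material
14 | (Z)-2-methoxyvinyllithium | CO/C=C\[Li] | intermediate (not isolated)
15 | lithium pentacarbonyl[(Z)-3-methoxyacryloyl]chromate | [Li+].CO/C=C\C([O-])=[Cr](=C=O)(=C=O)(=C=O)(=C=O)=C=O | intermediate (not isolated)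
16 | tetramethylammonium pentacarbonyl[(Z)-3-methoxyacryloyl]chromate | C[N+](C)(C)C.CO/C=C\C([O-])=[Cr](=C=O)(=C=O)(=C=O)(=C=O)=C=O | intermediate
17 | pentacarbonyl[(Z)-1-acetoxy-3-methoxyprop-2-en-1-ylidene]chromium | CO/C=C\C(OC(C)=O)=[Cr](=C=O)(=C=O)(=C=O)(=C=O)=C=O | intermediate (not isolated)
18 | pentacarbonyl[(Z)-3-methoxy-1-(propan-2-yloxy)prop-2-en-1-ylidene]chromium | CO/C=C\C(OC(C)C)=[Cr](=C=O)(=C=O)(=C=O)(=C=O)=C=O | intermediate
19 | tricarbonylchromium complex of 20, Cr(CO)3 bound η6 to ring B (written as two dot-joined parts) | COc1cc(OC(C)C)cc(-c2cc(=O)c3c(OC)c(OC)c(OC)cc3o2)c1O.O=C=[Cr](=C=O)=C=O | intermediate (not isolated)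
20 | 2-[2-hydroxy-3-methoxy-5-(propan-2-yloxy)phenyl]-5,6,7-trimethoxy-4H-chromen-4-one | COc1cc(OC(C)C)cc(-c2cc(=O)c3c(OC)c(OC)c(OC)cc3o2)c1O | intermediate
21 | 2-[2,3-dimethoxy-5-(propan-2-yloxy)phenyl]-5,6,7-trimethoxy-4H-chromen-4-one | COc1cc(OC(C)C)cc(-c2cc(=O)c3c(OC)c(OC)c(OC)cc3o2)c1OC | intermediate
22 | 5-(dichloroboryloxy)-2-[5-(dichloroboryloxy)-2,3-dimethoxyphenyl]-6,7-dimethoxy-4H-chromen-4-one | COc1cc(OB(Cl)Cl)cc(-c2cc(=O)c3c(OB(Cl)Cl)c(OC)c(OC)cc3o2)c1OC | intermediate (not isolated)
23 | 5-hydroxy-2-(5-hydroxy-2,3-dimethoxyphenyl)-6,7-dimethoxy-4H-chromen-4-one | COc1cc(O)cc(-c2cc(=O)c3c(O)c(OC)c(OC)cc3o2)c1OC | target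

**Count and risks**

Total step count: 11. Longest linear sequence: 8 steps (steps 1–5, then 9–11); the carbene arm (steps 6–8) joins at step 9.

Steps most likely to fail:

1. Step 9. The donor-stabilised carbene may lose CO only sluggishly. The electron-poor, conjugated alkyne may oligomerise at chromium, or insert without CO incorporation and close a five-membered ring, so that little phenol forms. The fallback builds ring B from a benzaldehyde and closes ring C last; it sets out from acetophenone 3 and rejoins the route at 21. Commercial 5-bromo-2,3-dimethoxybenzaldehyde is borylated (B2pin2, PdCl2(dppf), KOAc, dioxane, 90 °C) to 2,3-dimethoxy-5-(4,4,5,5-tetramethyl-1,3,2-dioxaborolan-2-yl)benzaldehyde F1. Oxidation (NaBO3·4H2O, THF/H2O, rt) gives 5-hydroxy-2,3-dimethoxybenzaldehyde F2, and alkylation (2-bromopropane, K2CO3, DMF) gives 2,3-dimethoxy-5-(propan-2-yloxy)benzaldehyde F3. Claisen–Schmidt condensation of this aldehyde with 3 (KOH, EtOH, rt) should give the chalcone (E)-1-(6-hydroxy-2,3,4-trimethoxyphenyl)-3-[2,3-dimethoxy-5-(propan-2-yloxy)phenyl]prop-2-en-1-one F4. Oxidative cyclisation with catalytic I2 in DMSO at 120 °C then closes ring C to 21.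

2. Step 7. β-Elimination of LiOMe from the vinyllithium (to acetylene) may outrun its addition to the poorly soluble Cr(CO)6, or a residue of the E bromide may fragment on exchange, leaving little acylate. The fallback reverses the polarity and brings the vinyl unit in as an acid chloride; it sets out from 13 and rejoins the route at 20. Cr(CO)6 13 is reduced with potassium graphite C8K (THF, −78 °C to rt) to dipotassium pentacarbonylchromate K2Cr(CO)5 F5. This is acylated at −78 °C with (E)-3-methoxyacryloyl chloride F6, made from commercial (E)-3-methoxyacrylic acid and oxalyl chloride, to give potassium pentacarbonyl[(E)-3-methoxyacryloyl]chromate F7. Cation exchange with Me4NBr gives tetramethylammonium pentacarbonyl[(E)-3-methoxyacryloyl]chromate F8. AcBr at −40 °C gives pentacarbonyl[(E)-1-acetoxy-3-methoxyprop-2-en-1-ylidene]chromium F9, which with propan-2-ol gives pentacarbonyl[(E)-3-methoxy-1-(propan-2-yloxy)prop-2-en-1-ylidene]chromium F10. This E isomer of 18 is heated with alkyne 9 under the conditions of step 9 and should give 20 by way of the same arene complex 19.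

3. Step 5. Methoxide generated from K2CO3 in MeOH may add to C2 of the pyranone and open ring C, or add to the newly formed conjugated alkyne, and the hydrated aldehyde may react slowly. The fallback avoids alkoxide altogether; it sets out from 8 and rejoins the route at 9. Corey–Fuchs olefination (CBr4, PPh3, CH2Cl2, 0 °C) gives 2-(2,2-dibromoethenyl)-5,6,7-trimethoxy-4H-chromen-4-one F11. Selective hydrogenolysis of the bromine trans to the chromone (Bu3SnH, catalytic Pd(PPh3)4 as zerovalent palladium source, toluene, rt) gives 2-[(Z)-2-bromoethenyl]-5,6,7-trimethoxy-4H-chromen-4-one F12. Anti-elimination of HBr with DBU in MeCN at rt then gives 9.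

Further compounds
F1 | step 9 | 2,3-dimethoxy-5-(4,4,5,5-tetramethyl-1,3,2-dioxaborolan-2-yl)benzaldehyde | COc1cc(B2OC(C)(C)C(C)(C)O2)cc(C=O)c1OC
F2 | step 9 | 5-hydroxy-2,3-dimethoxybenzaldehyde | COc1cc(O)cc(C=O)c1OC
F3 | step 9 | 2,3-dimethoxy-5-(propan-2-yloxy)benzaldehyde | COc1cc(OC(C)C)cc(C=O)c1OC
F4 | step 9 | (E)-1-(6-hydroxy-2,3,4-trimethoxyphenyl)-3-[2,3-dimethoxy-5-(propan-2-yloxy)phenyl]prop-2-en-1-one | COc1cc(OC(C)C)cc(/C=C/C(=O)c2c(O)cc(OC)c(OC)c2OC)c1OC
F5 | step 7 | dipotassium pentacarbonylchromate K2Cr(CO)5 | [K+].[K+].O=C=[Cr-2](=C=O)(=C=O)(=C=O)=C=O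
F6 | step 7 | (E)-3-methoxyacryloyl chloride | CO/C=C/C(Cl)=O
F7 | step 7 | potassium pentacarbonyl[(E)-3-methoxyacryloyl]chromate | [K+].CO/C=C/C([O-])=[Cr](=C=O)(=C=O)(=C=O)(=C=O)=C=O
F8 | step 7 | tetramethylammonium pentacarbonyl[(E)-3-methoxyacryloyl]chromate | C[N+](C)(C)C.CO/C=C/C([O-])=[Cr](=C=O)(=C=O)(=C=O)(=C=O)=C=O
F9 | step 7 | pentacarbonyl[(E)-1-acetoxy-3-methoxyprop-2-en-1-ylidene]chromium | CO/C=C/C(OC(C)=O)=[Cr](=C=O)(=C=O)(=C=O)(=C=O)=C=O
F10 | step 7 | pentacarbonyl[(E)-3-methoxy-1-(propan-2-yloxy)prop-2-en-1-ylidene]chromium | CO/C=C/C(OC(C)C)=[Cr](=C=O)(=C=O)(=C=O)(=C=O)=C=O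
F11 | step 5 | 2-(2,2-dibromoethenyl)-5,6,7-trimethoxy-4H-chromen-4-one | BrC(Br)=Cc1cc(=O)c2c(OC)c(OC)c(OC)cc2o1
F12 | step 5 | 2-[(Z)-2-bromoethenyl]-5,6,7-trimethoxy-4H-chromen-4-one | Br/C=C\c1cc(=O)c2c(OC)c(OC)c(OC)cc2o1
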